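Numbering the chain from the ketone carbon (C1), ring A (the 2-hydroxyphenyl ring) carries one carbon substituent only, C11, ortho to its hydroxyl. An ortho-alkylphenol of this kind is an isomer of a 6-alkylidenecyclohex-2-en-1-one, so the C11–ring A bond is made while ring A is still a cyclohexenone. A Mukaiyama aldol condensation joins the α′ carbon of cyclohexenone, as its cross-conjugated silyl dienol ether, to the aldehyde of a linear keto aldehyde that already bears ring B as its trimethyl ether, in one telescoped operation and without closing a ring. Redox-neutral isoaromatization then creates ring A, and ether cleavage frees the phloroglucinol. The target has no stereocentre.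

Key step: step 6

Remark: ring B is the 2,4,6-trihydroxyphenyl ring; the aldol of step 6 is carried on crude through mesylation and elimination, so the condensation is counted as one step.

Step 1
Reactants: 1 undec-10-enoyl chloride
Product: 2 N-methoxy-N-methylundec-10-enamide
Conditions: MeNHOMe·HCl, Et3N (2.2 equiv), CH2Cl2, 0 °C → rt
Reagents that add atoms: N,O-dimethylhydroxylamine hydrochloride, CNOC.Cl
Why: Nucleophilic acyl substitution of the acid chloride by the hydroxylamine released from its salt should give the Weinreb amide cleanly, the terminal alkene being a spectator.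

Step 2
Reactants: 3 1,3,5-trimethoxybenzene; 2 N-methoxy-N-methylundec-10-enamide
Product: 6 1-(2,4,6-trimethoxyphenyl)undec-10-en-1-one, via 2,4,6-trimethoxyphenyllithium 4 (not isolated), via tetrahedral lithium adduct 5 (not isolated)
Conditions: 3, n-BuLi, THF, 0 °C → rt; then 2, −78 → 0 °C; 1 M aq. HCl
Reagents that add atoms: none
Why: Directed ortho-lithiation between two methoxy groups gives aryllithium 4, which should add only once to the amide because chelate 5 persists until the acidic quench (Weinreb ketone synthesis).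

Step 3
Reactants: 6 1-(2,4,6-trimethoxyphenyl)undec-10-en-1-one
Product: 8 11-hydroxy-1-(2,4,6-trimethoxyphenyl)undecan-1-one, via B-alkyl-9-BBN borane 7 (not isolated)
Conditions: 9-BBN (0.5 M in THF, 1.3 equiv), 0 °C → rt; then 3 M aq. NaOH, 30% H2O2, 0 °C → rt
Reagents that add atoms: hydrogen peroxide, OO
Why: Anti-Markovnikov hydroboration–oxidation of the terminal alkene by the bulky dialkylborane should give the primary alcohol, while the aryl ketone, twisted and shielded by two ortho methoxy groups, should be reduced far more slowly; any over-reduced diol would be re-oxidized to the ketone in step 4.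

Step 4
Reactants: 8 11-hydroxy-1-(2,4,6-trimethoxyphenyl)undecan-1-one
Product: 9 11-oxo-11-(2,4,6-trimethoxyphenyl)undecanal
Conditions: Dess–Martin periodinane (1.5 equiv), CH2Cl2, 0 °C → rt
Reagents that add atoms: none
Why: Dess–Martin oxidation should convert the primary alcohol into the aldehyde without over-oxidation and leave the aryl ketone and the ethers untouched.

Step 5
Reactants: 10 cyclohex-2-en-1-one
Product: 12 2-(trimethylsilyloxy)cyclohexa-1,3-diene, via lithium cyclohexa-1,5-dien-1-olate 11 (not isolated)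
Conditions: LiN(i-Pr)2, THF, −78 °C; Me3SiCl, −78 °C → rt; distillation
Reagents that add atoms: chlorotrimethylsilane, C[Si](C)(C)Cl
Why: Kinetic deprotonation by the hindered lithium amide occurs at the α′ carbon (C6) of the enone, and O-silylation of dienolate 11 fixes the cross-conjugated 2-silyloxy diene (kinetic silyl enol ether formation).

Step 6
Reactants: 9 11-oxo-11-(2,4,6-trimethoxyphenyl)undecanal; 12 2-(trimethylsilyloxy)cyclohexa-1,3-diene
Product: 15 (E)-6-[11-oxo-11-(2,4,6-trimethoxyphenyl)undecylidene]cyclohex-2-en-1-one, via β-hydroxy enone 13 (not isolated), via mesylate 14 (not isolated)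
Conditions: 9, TiCl4 (1.2 equiv), CH2Cl2, −78 °C, then 12 (1.5 equiv); cold H2O quench, crude 13; MsCl, Et3N, CH2Cl2, 0 °C; then DBU, 0 °C → rt
Reagents that add atoms: none
Why: TiCl4 activates the aldehyde of 9 and dienol ether 12 attacks through C1, its only nucleophilic carbon (the α′ carbon of cyclohexenone), in an open transition state to give aldol 13 after loss of the silyl group (Mukaiyama aldol addition); mesylation and E1cB elimination with DBU then give the conjugated exocyclic alkene, the whole being an aldol condensation of the kind established for 2-silyloxy-1,3-dienes and for the α′ position of cyclohexenones. No ring is closed; the one new skeletal bond joins chain carbon C11 to the future ortho carbon of ring A. The two stereocentres of 13 are transient and vanish on elimination, and the alkene should be E because the chain avoids the carbonyl oxygen, although either isomer would serve since step 7 removes this element too. The selectivity needed is positional on the nucleophile and chemoselective on the electrophile: the cross-conjugated dienol ether cannot react at the γ carbon, and the aryl ketone of 9, twisted out of conjugation and flanked by two ortho methoxy groups, is far less electrophilic than the unhindered aldehyde. A second addition is not expected because the product enone is a much poorer acceptor than the titanium-bound aldehyde at −78 °C.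

Step 7
Reactants: 15 (E)-6-[11-oxo-11-(2,4,6-trimethoxyphenyl)undecylidene]cyclohex-2-en-1-one
Product: 17 11-(2-hydroxyphenyl)-1-(2,4,6-trimethoxyphenyl)undecan-1-one, via cyclohexa-2,5-dienone tautomer 16 (not isolated)
Conditions: RhCl3·3H2O (5 mol %), EtOH, 80–100 °C (sealed tube)
Reagents that add atoms: none
Why: A rhodium hydride formed in ethanol should add to and eliminate from the exocyclic alkene (transition-metal-catalysed olefin isomerization), moving it into the ring as dienone 16, whose enolization to the phenol is driven by aromatization.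

Step 8
Reactants: 17 11-(2-hydroxyphenyl)-1-(2,4,6-trimethoxyphenyl)undecan-1-one
Product: 19 11-(2-hydroxyphenyl)-1-(2,4,6-trihydroxyphenyl)undecan-1-one (target), via tetrakis(dibromoboryl) ether 18 (not isolated)
Conditions: BBr3 (8 equiv), CH2Cl2, −78 °C → rt; then H2O, 0 °C
Reagents that add atoms: none
Why: BBr3 coordinates each ether oxygen and bromide removes the methyl group by SN2 (Lewis-acid ether cleavage), the ortho ethers being assisted by chelation to the ketone and the para ether by excess reagent, and hydrolysis of borate 18 should free the four phenols.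

Compound list
1 | undec-10-enoyl chloride | C=CCCCCCCCCC(=O)Cl | starting material
2 | N-methoxy-N-methylundec-10-enamide | C=CCCCCCCCCC(=O)N(C)OC | intermediate
3 | 1,3,5-trimethoxybenzene | COc1cc(OC)cc(OC)c1 | starting material
4 | 2,4,6-trimethoxyphenyllithium | [Li]c1c(OC)cc(OC)cc1OC | intermediate (not isolated)
5 | lithium 1-[methoxy(methyl)amino]-1-(2,4,6-trimethoxyphenyl)undec-10-en-1-olate (racemic) | [Li]OC(CCCCCCCCC=C)(N(C)OC)c1c(OC)cc(OC)cc1OC | intermediate (not isolated)
6 | 1-(2,4,6-trimethoxyphenyl)undec-10-en-1-one | C=CCCCCCCCCC(=O)c1c(OC)cc(OC)cc1OC | intermediate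
7 | 11-(9-borabicyclo[3.3.1]nonan-9-yl)-1-(2,4,6-trimethoxyphenyl)undecan-1-one | O=C(CCCCCCCCCCB1C2CCCC1CCC2)c1c(OC)cc(OC)cc1OC | intermediate (not isolated)
8 | 11-hydroxy-1-(2,4,6-trimethoxyphenyl)undecan-1-one | O=C(CCCCCCCCCCO)c1c(OC)cc(OC)cc1OC | intermediate
9 | 11-oxo-11-(2,4,6-trimethoxyphenyl)undecanal | O=CCCCCCCCCCC(=O)c1c(OC)cc(OC)cc1OC | intermediate
10 | cyclohex-2-en-1-one | O=C1C=CCCC1 | starting material
11 | lithium cyclohexa-1,5-dien-1-olate | [Li+].[O-]C1=CCCC=C1 | intermediate (not isolated)
12 | 2-(trimethylsilyloxy)cyclohexa-1,3-diene | C[Si](C)(C)OC1=CCCC=C1 | intermediate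
13 | 6-[1-hydroxy-11-oxo-11-(2,4,6-trimethoxyphenyl)undecyl]cyclohex-2-en-1-one (racemic, both diastereomers) | O=C1C=CCCC1C(O)CCCCCCCCCC(=O)c1c(OC)cc(OC)cc1OC | intermediate (not isolated)
14 | 1-(2-oxocyclohex-3-en-1-yl)-11-oxo-11-(2,4,6-trimethoxyphenyl)undecyl methanesulfonate (racemic, both diastereomers) | O=C1C=CCCC1C(OS(C)(=O)=O)CCCCCCCCCC(=O)c1c(OC)cc(OC)cc1OC | intermediate (not isolated)
15 | (E)-6-[11-oxo-11-(2,4,6-trimethoxyphenyl)undecylidene]cyclohex-2-en-1-one | O=C1C=CCC/C1=C\CCCCCCCCCC(=O)c1c(OC)cc(OC)cc1OC | intermediate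
16 | 2-[11-oxo-11-(2,4,6-trimethoxyphenyl)undecyl]cyclohexa-2,5-dien-1-one | O=C1C=CCC=C1CCCCCCCCCCC(=O)c1c(OC)cc(OC)cc1OC | intermediate (not isolated)
17 | 11-(2-hydroxyphenyl)-1-(2,4,6-trimethoxyphenyl)undecan-1-one | O=C(CCCCCCCCCCc1ccccc1O)c1c(OC)cc(OC)cc1OC | intermediate
18 | 11-[2-(dibromoboryloxy)phenyl]-1-[2,4,6-tris(dibromoboryloxy)phenyl]undecan-1-one | O=C(CCCCCCCCCCc1ccccc1OB(Br)Br)c1c(OB(Br)Br)cc(OB(Br)Br)cc1OB(Br)Br | intermediate (not isolated)
19 | 11-(2-hydroxyphenyl)-1-(2,4,6-trihydroxyphenyl)undecan-1-one | O=C(CCCCCCCCCCc1ccccc1O)c1c(O)cc(O)cc1O | target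

Total step count: 8. Longest linear sequence: 7 steps (steps 1 to 4 and 6 to 8); step 5 is a one-step branch.

Steps most likely to fail

Step 6 (key step). The Lewis acid may be tied up by the ketone and ether oxygens of 9, so that the silyl dienol ether is only hydrolysed. The cross-conjugated dienone may also add to itself or aromatize in an uncontrolled way during the basic elimination. The fallback forms the same C11–ring A bond from an aromatic partner by a B-alkyl Suzuki–Miyaura coupling; it sets out from alkene 6 and comes back to the route at target 19. Borane 7, made from 6 as in step 3, is coupled without oxidation with 2-iodoanisole (PdCl2(dppf), K3PO4, THF/DMF/H2O, 60 °C) to give 11-(2-methoxyphenyl)-1-(2,4,6-trimethoxyphenyl)undecan-1-one F1. BBr3 under the conditions of step 8 should then cleave its four methyl ethers to give 19.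

Step 7. Migration of the trisubstituted exocyclic alkene into the ring may be slower than conjugate reduction by the rhodium hydride in hot ethanol, or slower than oligomerization of the dienone. The fallback separates saturation from aromatization; it sets out from 15 and comes back at 17. Hydrogenation of both alkenes of 15 (H2, palladium on carbon (Pd/C), EtOAc, rt) should give 2-[11-oxo-11-(2,4,6-trimethoxyphenyl)undecyl]cyclohexan-1-one F2 (racemic). Aerobic dehydrogenation of its cyclohexanone ring (Pd(O2CCF3)2, 2-(dimethylamino)pyridine, TsOH, O2, DMSO, 80 °C) should then give phenol 17; the shielded acyclic aryl ketone should not be dehydrogenated.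

Step 8. The cleavage may stall once the two ortho ethers are gone, because the boron chelate between the ortho oxygens and the ketone deactivates the para ether. Forcing it may detach the acyl chain from the very electron-rich ring. The fallback replaces the methyl ethers by benzyl ethers, which are removed by hydrogenolysis without a Lewis acid; it sets out from Weinreb amide 2 and comes back at target 19.
- 1,3,5-Tris(benzyloxy)benzene F3 is lithiated between two benzyloxy groups (n-BuLi, THF, 0 °C) to 2,4,6-tris(benzyloxy)phenyllithium F4.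
- F4 adds to 2 to give the tetrahedral lithium adduct F5 and, after the acidic quench, 1-[2,4,6-tris(benzyloxy)phenyl]undec-10-en-1-one F6.
- The conditions of steps 3 to 7 then apply unchanged. 9-BBN gives the B-alkyl borane F7 and oxidation the primary alcohol F8. Dess–Martin oxidation gives the keto aldehyde F9. The aldol with 12 gives the β-hydroxy enone F10, its mesylate F11 and the (E)-alkylidene enone F12. RhCl3·3H2O gives the cyclohexa-2,5-dienone F13 and the tris(benzyl ether) phenol F14.
- Hydrogenolysis of F14 (H2, palladium on carbon (Pd/C), EtOAc/MeOH, rt) should give 19.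

Further compounds
F1 | step 6 | 11-(2-methoxyphenyl)-1-(2,4,6-trimethoxyphenyl)undecan-1-one | COc1ccccc1CCCCCCCCCCC(=O)c1c(OC)cc(OC)cc1OC
F2 | step 7 | 2-[11-oxo-11-(2,4,6-trimethoxyphenyl)undecyl]cyclohexan-1-one (racemic) | O=C1CCCCC1CCCCCCCCCCC(=O)c1c(OC)cc(OC)cc1OC
F3 | step 8 | 1,3,5-tris(benzyloxy)benzene | c1c(OCc2ccccc2)cc(OCc2ccccc2)cc1OCc1ccccc1
F4 | step 8 | 2,4,6-tris(benzyloxy)phenyllithium | [Li]c1c(OCc2ccccc2)cc(OCc2ccccc2)cc1OCc1ccccc1
F5 | step 8 | lithium 1-[methoxy(methyl)amino]-1-[2,4,6-tris(benzyloxy)phenyl]undec-10-en-1-olate (racemic) | [Li]OC(CCCCCCCCC=C)(N(C)OC)c1c(OCc2ccccc2)cc(OCc2ccccc2)cc1OCc1ccccc1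
F6 | step 8 | 1-[2,4,6-tris(benzyloxy)phenyl]undec-10-en-1-one | C=CCCCCCCCCC(=O)c1c(OCc2ccccc2)cc(OCc2ccccc2)cc1OCc1ccccc1
F7 | step 8 | 11-(9-borabicyclo[3.3.1]nonan-9-yl)-1-[2,4,6-tris(benzyloxy)phenyl]undecan-1-one | O=C(CCCCCCCCCCB1C2CCCC1CCC2)c1c(OCc2ccccc2)cc(OCc2ccccc2)cc1OCc1ccccc1
F8 | step 8 | 11-hydroxy-1-[2,4,6-tris(benzyloxy)phenyl]undecan-1-one | O=C(CCCCCCCCCCO)c1c(OCc2ccccc2)cc(OCc2ccccc2)cc1OCc1ccccc1
F9 | step 8 | 11-oxo-11-[2,4,6-tris(benzyloxy)phenyl]undecanal | O=CCCCCCCCCCC(=O)c1c(OCc2ccccc2)cc(OCc2ccccc2)cc1OCc1ccccc1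
F10 | step 8 | 6-{1-hydroxy-11-oxo-11-[2,4,6-tris(benzyloxy)phenyl]undecyl}cyclohex-2-en-1-one (racemic, both diastereomers) | O=C1C=CCCC1C(O)CCCCCCCCCC(=O)c1c(OCc2ccccc2)cc(OCc2ccccc2)cc1OCc1ccccc1
F11 | step 8 | 1-(2-oxocyclohex-3-en-1-yl)-11-oxo-11-[2,4,6-tris(benzyloxy)phenyl]undecyl methanesulfonate (racemic, both diastereomers) | O=C1C=CCCC1C(OS(C)(=O)=O)CCCCCCCCCC(=O)c1c(OCc2ccccc2)cc(OCc2ccccc2)cc1OCc1ccccc1
F12 | step 8 | (E)-6-{11-oxo-11-[2,4,6-tris(benzyloxy)phenyl]undecylidene}cyclohex-2-en-1-one | O=C1C=CCC/C1=C\CCCCCCCCCC(=O)c1c(OCc2ccccc2)cc(OCc2ccccc2)cc1OCc1ccccc1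
F13 | step 8 | 2-{11-oxo-11-[2,4,6-tris(benzyloxy)phenyl]undecyl}cyclohexa-2,5-dien-1-one | O=C1C=CCC=C1CCCCCCCCCCC(=O)c1c(OCc2ccccc2)cc(OCc2ccccc2)cc1OCc1ccccc1
F14 | step 8 | 11-(2-hydroxyphenyl)-1-[2,4,6-tris(benzyloxy)phenyl]undecan-1-one | O=C(CCCCCCCCCCc1ccccc1O)c1c(OCc2ccccc2)cc(OCc2ccccc2)cc1OCc1ccccc1
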